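**Retrosynthetic overview**
1. The C3 ester is cut into (S)-4-silyloxyhex-2-ynoic acid and hex-2-ynoic acid; both alkynes are reduced to the (Z)-enoates last, so a free γ-hydroxy (Z)-enoate (which would lactonize) never exists.
2. Ring-B oxygens: C8–OH from equatorial hydride attack on a C8 ketone, C9–OH from Rubottom oxidation of the C8 silyl enol ether (C8=C9), C7 by equilibration α to that ketone; the angular methyl C14 from a formyl group.
3. Enabling feature: ring B (C5–C10) has a quaternary fusion carbon C5 carrying the one-carbon group C14 and oxygen at C8. It is therefore the retron of a Diels–Alder reaction between a 2-silyloxydiene C7=C8(OSi)–C9=C10 and a 2-substituted acrolein C6=C5–C14HO, and the chain C1–C4 that joins C10 to C5 makes it intramolecular.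
4. Key event: silylation of the acyclic enone–enal 15 triggers a type 1 intramolecular Diels–Alder reaction that forms C5–C10 and C6–C7 together; rings A and B are closed in the same operation.
5. Precursor 15 comes from an Evans syn-aldol (C3/C4), a methyl ketone → enol triflate → carbonylative formylation (C5=C6, C14), and a cross-metathesis with a methallyl carbinol ether (C7–C13).

Key step: step 12

Remark: eremophilane locants are used for ring compounds (ring A = C1–C5, C10; ring B = C5–C10; isopropenyl C11–C13 on C7; C14 on C5; C15 on C4); ether 10 is used as the racemate, so 11, 13 and 14 are epimer pairs at the carbinol carbon that is oxidized in step 11; (S)-pent-1-yn-3-ol and 2-methylallylmagnesium chloride are taken as purchasable.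

**Step 1**
Reactants: 1 (S)-4-benzyl-3-propanoyl-1,3-oxazolidin-2-one; 2 pent-4-enal
Product: 3 (S)-4-benzyl-3-[(2S,3R)-3-hydroxy-2-methylhept-6-enoyl]-1,3-oxazolidin-2-one
Conditions: Bu2BOTf, i-Pr2NEt, CH2Cl2, −78 → 0 °C; then 2, −78 → 0 °C; pH 7 buffer
Reagents that add atoms: none
Why: Evans syn-aldol reaction: the (Z)-boron enolate reacts through a Zimmerman–Traxler chair on the face away from the benzyl group, which sets the syn pair that becomes C4 (methyl) and C3 (oxygen) as (2S,3R).

**Step 2**
Reactants: 3 aldol adduct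
Product: 4 (2S,3R)-3-hydroxy-N-methoxy-N,2-dimethylhept-6-enamide
Conditions: MeNHOMe·HCl, AlMe3, CH2Cl2, −10 °C → rt
Reagents that add atoms: N,O-dimethylhydroxylamine hydrochloride, CNOC.Cl
Why: Aluminium amide transamidation (Weinreb amide formation) of the β-hydroxy imide should proceed through the chelated aluminium alkoxide without epimerization and release the auxiliary.

**Step 3**
Reactants: 4 hydroxy Weinreb amide
Product: 5 (2S,3R)-N-methoxy-N,2-dimethyl-3-[(triethylsilyl)oxy]hept-6-enamide
Conditions: Et3SiCl, imidazole, CH2Cl2, 0 °C → rt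
Reagents that add atoms: chlorotriethylsilane, CC[Si](Cl)(CC)CC
Why: Standard silylation of the secondary alcohol; the TES ether should last until the acidic methanolysis of step 17.

**Step 4**
Reactants: 5 silylated Weinreb amide
Product: 6 (3S,4R)-3-methyl-4-[(triethylsilyl)oxy]oct-7-en-2-one
Conditions: MeMgBr, THF, 0 °C
Reagents that add atoms: methylmagnesium bromide, C[Mg]Br
Why: Grignard addition to a Weinreb amide stops at the ketone through the stable magnesium chelate; the carbonyl carbon of 6 becomes C5.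

**Step 5**
Reactants: 7 acrolein; 8 2-methylallylmagnesium chloride (CH2=C(CH3)CH2MgCl)
Product: 9 (±)-5-methylhexa-1,5-dien-3-ol
Conditions: THF, −78 → 0 °C; aqueous work-up
Reagents that add atoms: none
Why: 1,2-Addition of the allylic Grignard reagent to the enal gives the carbinol, racemic on purpose because this carbon becomes the C8 carbonyl in step 11.

**Step 6**
Reactants: 9 dienol
Product: 10 (±)-1-methoxy-4-{[(5-methylhexa-1,5-dien-3-yl)oxy]methyl}benzene
Conditions: NaH, PMBCl, Bu4NI (cat.), THF/DMF, 0 °C → rt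
Reagents that add atoms: 4-methoxybenzyl chloride, COc1ccc(CCl)cc1
Why: Williamson etherification gives a PMB ether that can be removed oxidatively in step 10 without touching the TES ether.

**Step 7**
Reactants: 6 methyl ketone; 10 PMB ether (3 equiv)
Product: 11 (3S,4R,7E)-9-[(4-methoxyphenyl)methoxy]-3,11-dimethyl-4-[(triethylsilyl)oxy]dodeca-7,11-dien-2-one
Conditions: second-generation Hoveyda–Grubbs catalyst RuCl2(=CH-C6H4-2-O-i-Pr)(SIMes) (5 mol %), CH2Cl2, 40 °C
Reagents that add atoms: none
Why: Olefin cross-metathesis between the terminal alkene of 6 and the monosubstituted vinyl group of 10 should give the (E)-alkene (future C9=C10) under thermodynamic control, with the 1,1-disubstituted isopropenyl group and the ketone as spectators.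

**Step 8**
Reactants: 11 ketone
Product: 12 (3S,4R,7E)-9-[(4-methoxyphenyl)methoxy]-3,11-dimethyl-4-[(triethylsilyl)oxy]dodeca-1,7,11-trien-2-yl trifluoromethanesulfonate
Conditions: KN(SiMe3)2, THF, −78 °C; PhNTf2, −78 → 0 °C
Reagents that add atoms: N-phenylbis(trifluoromethanesulfonimide), O=S(=O)(N(c1ccccc1)S(=O)(=O)C(F)(F)F)C(F)(F)F
Why: Enol triflate formation: kinetic deprotonation at the methyl group by the hindered amide base and O-triflation give the 1,1-disubstituted enol triflate without touching the α-stereocentre.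

**Step 9**
Reactants: 12 enol triflate
Product: 13 (3R,4R,7E)-9-[(4-methoxyphenyl)methoxy]-3,11-dimethyl-2-methylidene-4-[(triethylsilyl)oxy]dodeca-7,11-dienal
Conditions: Pd(PPh3)4 (5 mol %), CO (1 atm), Bu3SnH (slow addition), LiCl, THF, 50 °C
Reagents that add atoms: carbon monoxide, [C-]#[O+]
Why: Stille-type reductive carbonylation of a vinyl triflate (oxidative addition, CO insertion, hydride transfer from tin) should give the 2-substituted acrolein under neutral conditions.

**Step 10**
Reactants: 13 PMB ether enal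
Product: 14 (3R,4R,7E)-9-hydroxy-3,11-dimethyl-2-methylidene-4-[(triethylsilyl)oxy]dodeca-7,11-dienal
Conditions: DDQ, CH2Cl2/pH 7 buffer, 0 °C
Reagents that add atoms: none
Why: Oxidative PMB cleavage with DDQ (through the benzylic oxocarbenium ion) should free the allylic alcohol and leave the silyl ether and the enal intact.

**Step 11**
Reactants: 14 allylic alcohol
Product: 15 (3R,4R,7E)-3,11-dimethyl-2-methylidene-9-oxo-4-[(triethylsilyl)oxy]dodeca-7,11-dienal
Conditions: Dess–Martin periodinane, pyridine, CH2Cl2, 0 °C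
Reagents that add atoms: none
Why: Dess–Martin oxidation under buffered, non-basic conditions should give the vinyl ketone without moving the isopropenyl double bond into conjugation.

**Step 12**
Reactants: 15 enone–enal
Product: 17 (3R,4R,5R,7R,10S)-3,8-bis[(triethylsilyl)oxy]eremophila-8,11-dien-14-al (trans-fused; isopropenyl cis to the angular formyl group), via silyloxytriene 16 (not isolated)
Conditions: Et3SiOTf (1.1 equiv), Et3N (3 equiv), PhMe (0.01 M), −78 °C → rt, then 60 °C
Reagents that add atoms: triethylsilyl trifluoromethanesulfonate, CC[Si](CC)(CC)OS(=O)(=O)C(F)(F)F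
Why: Soft enolization of the ketone at the doubly activated CH2 (C7) gives the (Z)-2-silyloxytriene 16, whose diene C7=C8(OSi)–C9=C10 adds to the 2-substituted acrolein C5=C6 in a concerted, asynchronous, normal-electron-demand type 1 intramolecular Diels–Alder reaction in which the nucleophilic C7 bonds to the acrolein β-carbon C6, so tether and polarity ask for the same regiochemistry. The closest known reactions are silyl-triflate-triggered silyloxydiene intramolecular Diels–Alder reactions of enones and the endo-selective cyclization of 2-methylene trienals (1,7,9-decatrienes activated at the inner dienophile carbon) to trans-fused octalins with an angular formyl group. Ring B is closed as the six-membered cycloadduct ring by both new bonds (C5–C10 and C6–C7, boat-like transition state), and ring A is closed at the same time as the six-membered tether ring by the C5–C10 bond (chair-like C1–C4 tether). C5 and C10 are controlled by the endo position of the formyl group with the tether exo, which gives the trans ring fusion with an axial formyl group, while the tether chair that keeps the C3 silyloxy and C4 methyl groups equatorial selects the diene face and thus the absolute sense. C7 is controlled by the (Z)-enol ether geometry, which places the isopropenyl group outside and therefore cis to the formyl group; this centre is corrected in step 14. The step needs endo over exo selectivity and periselectivity: the second diene of 16 (C8=C7–C11=C12) could only react through an eight-membered tether ring, and the excess amine keeps the medium free of acid that could trigger a carbonyl-ene reaction between the cis formyl and isopropenyl groups.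

**Step 13**
Reactants: 17 silyl enol ether aldehyde
Product: 19 (3R,4R,5S,7R,9S,10R)-8-oxo-3,9-bis[(triethylsilyl)oxy]eremophil-11-en-14-al (isopropenyl still axial), via silyloxy epoxide 18 (not isolated)
Conditions: dimethyldioxirane (acetone solution, 1.05 equiv), CH2Cl2, −78 → 0 °C; evaporate; PhMe, 60 °C
Reagents that add atoms: dimethyldioxirane, CC1(C)OO1
Why: Rubottom oxidation: the dioxirane should epoxidize the electron-rich silyl enol ether, much faster than the isopropenyl group or the aldehyde, on the face opposite the axial formyl and isopropenyl groups, and 1,4-silyl migration of the silyloxy oxirane gives the ketone with the C9 oxygen equatorial and cis to H-10.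

**Step 14**
Reactants: 19 ketone with axial isopropenyl group
Product: 20 (3R,4R,5S,7S,9S,10R)-8-oxo-3,9-bis[(triethylsilyl)oxy]eremophil-11-en-14-al (isopropenyl equatorial, trans to the formyl group)
Conditions: DBU (0.2 equiv), CH2Cl2, 0 °C → rt, monitored
Reagents that add atoms: none
Why: Base-mediated epimerization α to the ketone through the enolate: the axial isopropenyl group, 1,3-diaxial to the angular formyl group, should move to the equatorial position, which sets C7 under thermodynamic control (α-protonation of the dienolate is faster than γ-protonation).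

**Step 15**
Reactants: 20 keto aldehyde
Product: 22 (3R,4R,5R,7S,9S,10R)-3,9-bis[(triethylsilyl)oxy]eremophil-11-en-8-one, via tosylhydrazone 21 (not isolated)
Conditions: TsNHNH2, THF, rt; evaporate; catecholborane, CHCl3, 0 °C; then NaOAc·3H2O, 60 °C
Reagents that add atoms: none
Why: The aldehyde, far more reactive than the doubly α-substituted ketone, should condense selectively with tosylhydrazine, and hydride reduction of the hydrazone followed by acetate-induced loss of sulfinate and dinitrogen (Kabalka variant of the Caglioti tosylhydrazone reduction) turns the formyl group into the angular methyl group.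

**Step 16**
Reactants: 22 ketone
Product: 23 (3R,4R,5R,7S,8R,9S,10R)-3,9-bis[(triethylsilyl)oxy]eremophil-11-en-8-ol
Conditions: LiBH(s-Bu)3, THF, −78 °C
Reagents that add atoms: none
Why: Stereoselective ketone reduction with a bulky hydride: attack from the equatorial direction should give the axial C8 alcohol, cis to the two flanking equatorial substituents.

**Step 17**
Reactants: 23 bis-silyl ether alcohol
Product: 25 (3R,4R,5R,7S,8R,9S,10R)-8,9-(isopropylidenedioxy)eremophil-11-en-3-ol, via triol 24 (not isolated)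
Conditions: PPTS, MeOH, rt; evaporate; 2,2-dimethoxypropane, acetone, rt
Reagents that add atoms: 2,2-dimethoxypropane, COC(C)(C)OC
Why: Acidic methanolysis removes both TES ethers, and only the cis-8,9-diol can form the five-membered isopropylidene acetal (transketalization), which leaves the C3 hydroxyl free.

**Step 18**
Reactants: 26 (S)-pent-1-yn-3-ol
Product: 27 (S)-tert-butyldimethyl(pent-1-yn-3-yloxy)silane
Conditions: TBSCl, imidazole, DMF, rt
Reagents that add atoms: tert-butyldimethylsilyl chloride, CC(C)(C)[Si](C)(C)Cl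
Why: Silylation protects the carbinol so that the alkyne can be metalated and carboxylated; the stereocentre is untouched.

**Step 19**
Reactants: 27 silyl ether
Product: 28 (S)-4-[(tert-butyldimethylsilyl)oxy]hex-2-ynoic acid
Conditions: n-BuLi, THF, −78 °C; CO2; then cold 1 M HCl
Reagents that add atoms: carbon dioxide, O=C=O
Why: Carboxylation of the lithium acetylide with carbon dioxide gives the ynoic acid directly.

**Step 20**
Reactants: 25 acetonide alcohol; 28 ynoic acid
Product: 29 (3R,4R,5R,7S,8R,9S,10R)-8,9-(isopropylidenedioxy)eremophil-11-en-3-yl (S)-4-[(tert-butyldimethylsilyl)oxy]hex-2-ynoate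
Conditions: DIC, DMAP (cat.), CH2Cl2, 0 °C → rt
Reagents that add atoms: none
Why: Steglich-type carbodiimide esterification of the only free hydroxyl (C3, equatorial); an alkynoic acid cannot undergo the Z → E isomerization that threatens a (Z)-enoic acid on activation.

**Step 21**
Reactants: 29 silyl ether ester
Product: 30 (3R,4R,5R,7S,8R,9S,10R)-8,9-(isopropylidenedioxy)eremophil-11-en-3-yl (S)-4-hydroxyhex-2-ynoate
Conditions: HF·pyridine, pyridine, THF, 0 °C → rt
Reagents that add atoms: none
Why: Fluoride-mediated desilylation; the γ-hydroxy ynoate cannot lactonize because the alkyne is linear, and the acetonide should survive the buffered reagent.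

**Step 22**
Reactants: 30 hydroxy ynoate; 31 hex-2-ynoic acid
Product: 32 (3R,4R,5R,7S,8R,9S,10R)-8,9-(isopropylidenedioxy)eremophil-11-en-3-yl (S)-4-(hex-2-ynoyloxy)hex-2-ynoate
Conditions: DIC, DMAP (cat.), CH2Cl2, 0 °C → rt
Reagents that add atoms: none
Why: Steglich esterification of the propargylic alcohol completes the side-chain skeleton.

**Step 23**
Reactants: 32 bis-ynoate
Product: 33 (3R,4R,5R,7S,8R,9S,10R)-8,9-(isopropylidenedioxy)eremophil-11-en-3-yl (2Z,4S)-4-[(2Z)-hex-2-enoyloxy]hex-2-enoate
Conditions: H2 (1 atm), Pd/CaCO3 poisoned with Pb(OAc)2 (Lindlar catalyst), quinoline, EtOAc, rt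
Reagents that add atoms: none
Why: Lindlar semi-hydrogenation: syn addition of hydrogen to both conjugated alkynes should give the two (Z)-enoates, while the 1,1-disubstituted isopropenyl alkene is not reduced on the poisoned catalyst.

**Step 24**
Reactants: 33 acetonide
Product: 34 (3R,4R,5R,7S,8R,9S,10R)-8,9-dihydroxyeremophil-11-en-3-yl (2Z,4S)-4-[(2Z)-hex-2-enoyloxy]hex-2-enoate (CNP0271544.1)
Conditions: AcOH/H2O (4:1), 40 °C
Reagents that add atoms: none
Why: Acid-catalyzed acetal hydrolysis frees the cis-diol under conditions that should not affect the esters, the (Z)-alkenes or the isopropenyl group.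

**Compound list**
1 | (S)-4-benzyl-3-propanoyl-1,3-oxazolidin-2-one | CCC(=O)N1[C@@H](Cc2ccccc2)COC1=O | starting material
2 | pent-4-enal | C=CCCC=O | starting material
3 | (S)-4-benzyl-3-[(2S,3R)-3-hydroxy-2-methylhept-6-enoyl]-1,3-oxazolidin-2-one | O=C(N1[C@@H](Cc2ccccc2)COC1=O)[C@@H](C)[C@H](O)CCC=C | intermediate
4 | (2S,3R)-3-hydroxy-N-methoxy-N,2-dimethylhept-6-enamide | CON(C)C(=O)[C@@H](C)[C@H](O)CCC=C | intermediate
5 | (2S,3R)-N-methoxy-N,2-dimethyl-3-[(triethylsilyl)oxy]hept-6-enamide | CON(C)C(=O)[C@@H](C)[C@H](O[Si](CC)(CC)CC)CCC=C | intermediate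
6 | (3S,4R)-3-methyl-4-[(triethylsilyl)oxy]oct-7-en-2-one | CC(=O)[C@@H](C)[C@H](O[Si](CC)(CC)CC)CCC=C | intermediate
7 | acrolein | C=CC=O | starting material
8 | 2-methylallylmagnesium chloride | CC(=C)C[Mg]Cl | starting material
9 | (±)-5-methylhexa-1,5-dien-3-ol | C=CC(O)CC(C)=C | intermediate
10 | (±)-1-methoxy-4-{[(5-methylhexa-1,5-dien-3-yl)oxy]methyl}benzene | C=CC(OCc1ccc(OC)cc1)CC(C)=C | intermediate
11 | (3S,4R,7E)-9-[(4-methoxyphenyl)methoxy]-3,11-dimethyl-4-[(triethylsilyl)oxy]dodeca-7,11-dien-2-one (C9 epimers) | CC(=O)[C@@H](C)[C@H](O[Si](CC)(CC)CC)CC/C=C/C(OCc1ccc(OC)cc1)CC(C)=C | intermediate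
12 | (3S,4R,7E)-9-[(4-methoxyphenyl)methoxy]-3,11-dimethyl-4-[(triethylsilyl)oxy]dodeca-1,7,11-trien-2-yl trifluoromethanesulfonate (C9 epimers) | C=C(OS(=O)(=O)C(F)(F)F)[C@@H](C)[C@H](O[Si](CC)(CC)CC)CC/C=C/C(OCc1ccc(OC)cc1)CC(C)=C | intermediate
13 | (3R,4R,7E)-9-[(4-methoxyphenyl)methoxy]-3,11-dimethyl-2-methylidene-4-[(triethylsilyl)oxy]dodeca-7,11-dienal (C9 epimers) | O=CC(=C)[C@@H](C)[C@H](O[Si](CC)(CC)CC)CC/C=C/C(OCc1ccc(OC)cc1)CC(C)=C | intermediate
14 | (3R,4R,7E)-9-hydroxy-3,11-dimethyl-2-methylidene-4-[(triethylsilyl)oxy]dodeca-7,11-dienal (C9 epimers) | O=CC(=C)[C@@H](C)[C@H](O[Si](CC)(CC)CC)CC/C=C/C(O)CC(C)=C | intermediate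
15 | (3R,4R,7E)-3,11-dimethyl-2-methylidene-9-oxo-4-[(triethylsilyl)oxy]dodeca-7,11-dienal | O=CC(=C)[C@@H](C)[C@H](O[Si](CC)(CC)CC)CC/C=C/C(=O)CC(C)=C | intermediate
16 | (3R,4R,7E,9Z)-3,11-dimethyl-2-methylidene-4,9-bis[(triethylsilyl)oxy]dodeca-7,9,11-trienal | O=CC(=C)[C@@H](C)[C@H](O[Si](CC)(CC)CC)CC/C=C/C(O[Si](CC)(CC)CC)=C/C(C)=C | intermediate (not isolated)
17 | (3R,4R,5R,7R,10S)-3,8-bis[(triethylsilyl)oxy]eremophila-8,11-dien-14-al (trans-fused; isopropenyl cis to the formyl group) | C=C(C)[C@H]1C[C@]2(C=O)[C@@H](C)[C@H](O[Si](CC)(CC)CC)CC[C@H]2C=C1O[Si](CC)(CC)CC | intermediate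
18 | 8,9-epoxide of 17 on the face of H-10 (8,9-epoxy-3,8-bis[(triethylsilyl)oxy]eremophil-11-en-14-al) | C=C(C)[C@H]1C[C@]2(C=O)[C@@H](C)[C@H](O[Si](CC)(CC)CC)CC[C@H]2[C@@H]3O[C@]13O[Si](CC)(CC)CC | intermediate (not isolated)
19 | (3R,4R,5S,7R,9S,10R)-8-oxo-3,9-bis[(triethylsilyl)oxy]eremophil-11-en-14-al (isopropenyl axial) | C=C(C)[C@H]1C[C@]2(C=O)[C@@H](C)[C@H](O[Si](CC)(CC)CC)CC[C@H]2[C@H](O[Si](CC)(CC)CC)C1=O | intermediate
20 | (3R,4R,5S,7S,9S,10R)-8-oxo-3,9-bis[(triethylsilyl)oxy]eremophil-11-en-14-al (isopropenyl equatorial) | C=C(C)[C@@H]1C[C@]2(C=O)[C@@H](C)[C@H](O[Si](CC)(CC)CC)CC[C@H]2[C@H](O[Si](CC)(CC)CC)C1=O | intermediate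
21 | (E)-N-tosylhydrazone of 20 at C14 | C=C(C)[C@@H]1C[C@]2(/C=N/NS(=O)(=O)c3ccc(C)cc3)[C@@H](C)[C@H](O[Si](CC)(CC)CC)CC[C@H]2[C@H](O[Si](CC)(CC)CC)C1=O | intermediate (not isolated)
22 | (3R,4R,5R,7S,9S,10R)-3,9-bis[(triethylsilyl)oxy]eremophil-11-en-8-one | C=C(C)[C@@H]1C[C@]2(C)[C@@H](C)[C@H](O[Si](CC)(CC)CC)CC[C@H]2[C@H](O[Si](CC)(CC)CC)C1=O | intermediate
23 | (3R,4R,5R,7S,8R,9S,10R)-3,9-bis[(triethylsilyl)oxy]eremophil-11-en-8-ol | C=C(C)[C@@H]1C[C@]2(C)[C@@H](C)[C@H](O[Si](CC)(CC)CC)CC[C@H]2[C@H](O[Si](CC)(CC)CC)[C@@H]1O | intermediate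
24 | (3R,4R,5R,7S,8R,9S,10R)-eremophil-11-ene-3,8,9-triol | C=C(C)[C@@H]1C[C@]2(C)[C@@H](C)[C@H](O)CC[C@H]2[C@H](O)[C@@H]1O | intermediate (not isolated)
25 | (3R,4R,5R,7S,8R,9S,10R)-8,9-(isopropylidenedioxy)eremophil-11-en-3-ol | C=C(C)[C@@H]1C[C@]2(C)[C@@H](C)[C@H](O)CC[C@H]2[C@@H]3OC(C)(C)O[C@H]13 | intermediate
26 | (S)-pent-1-yn-3-ol | C#C[C@H](CC)O | starting material
27 | (S)-tert-butyldimethyl(pent-1-yn-3-yloxy)silane | C#C[C@H](CC)O[Si](C)(C)C(C)(C)C | intermediate
28 | (S)-4-[(tert-butyldimethylsilyl)oxy]hex-2-ynoic acid | OC(=O)C#C[C@H](CC)O[Si](C)(C)C(C)(C)C | intermediate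
29 | (3R,4R,5R,7S,8R,9S,10R)-8,9-(isopropylidenedioxy)eremophil-11-en-3-yl (S)-4-[(tert-butyldimethylsilyl)oxy]hex-2-ynoate | C=C(C)[C@@H]1C[C@]2(C)[C@@H](C)[C@H](OC(=O)C#C[C@H](CC)O[Si](C)(C)C(C)(C)C)CC[C@H]2[C@@H]3OC(C)(C)O[C@H]13 | intermediate
30 | (3R,4R,5R,7S,8R,9S,10R)-8,9-(isopropylidenedioxy)eremophil-11-en-3-yl (S)-4-hydroxyhex-2-ynoate | C=C(C)[C@@H]1C[C@]2(C)[C@@H](C)[C@H](OC(=O)C#C[C@H](CC)O)CC[C@H]2[C@@H]3OC(C)(C)O[C@H]13 | intermediate
31 | hex-2-ynoic acid | CCCC#CC(=O)O | starting material
32 | (3R,4R,5R,7S,8R,9S,10R)-8,9-(isopropylidenedioxy)eremophil-11-en-3-yl (S)-4-(hex-2-ynoyloxy)hex-2-ynoate | C=C(C)[C@@H]1C[C@]2(C)[C@@H](C)[C@H](OC(=O)C#C[C@H](CC)OC(=O)C#CCCC)CC[C@H]2[C@@H]3OC(C)(C)O[C@H]13 | intermediate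
33 | (3R,4R,5R,7S,8R,9S,10R)-8,9-(isopropylidenedioxy)eremophil-11-en-3-yl (2Z,4S)-4-[(2Z)-hex-2-enoyloxy]hex-2-enoate | C=C(C)[C@@H]1C[C@]2(C)[C@@H](C)[C@H](OC(=O)/C=C\[C@H](CC)OC(=O)/C=C\CCC)CC[C@H]2[C@@H]3OC(C)(C)O[C@H]13 | intermediate
34 | (3R,4R,5R,7S,8R,9S,10R)-8,9-dihydroxyeremophil-11-en-3-yl (2Z,4S)-4-[(2Z)-hex-2-enoyloxy]hex-2-enoate (CNP0271544.1) | C=C(C)[C@@H]1C[C@]2(C)[C@@H](C)[C@H](OC(=O)/C=C\[C@H](CC)OC(=O)/C=C\CCC)CC[C@H]2[C@H](O)[C@@H]1O | target

**Step count and risks**
Total: 24 steps. Longest linear sequence: 20 steps (steps 1–4, 7–17, 20–24).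

Steps most likely to fail:

Step 12. While the adduct forms, silyl triflate and ammonium triflate are present; they may trigger a carbonyl-ene closure between the cis formyl and isopropenyl groups, or cleave the silyloxytriene before it cyclizes. The fallback reverses the order in which diene and dienophile are unmasked. It sets out from enol triflate 12: DDQ (CH2Cl2/pH 7 buffer) should give the hydroxy triflate F1, Dess–Martin oxidation the enone triflate F2, and Et3SiOTf/Et3N at −78 °C the silyloxytriene triflate F3, which can be isolated because no dienophile is present. The formylation of step 9 (Pd(PPh3)4, CO, Bu3SnH, LiCl, THF, 50 °C) then generates trienal 16 in a neutral medium, where it should cyclize directly; the fallback comes back to the route at 17.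

Step 14. Under base, migration of the isopropenyl double bond into conjugation with the ketone may compete with simple inversion at C7. The fallback uses the conjugated isomer on purpose and sets out from 19: DBU (1 equiv), PhMe, 60 °C should drive all material to the isopropylidene ketone F4. The extended dienolate is then formed under equilibrating conditions (KOt-Bu, t-BuOH/THF, 0 °C) and quenched inversely into cold aqueous AcOH; kinetic α-protonation from the axial direction should give the equatorial isopropenyl group. The fallback comes back to the route at 20.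

Step 15. Chemoselectivity between the hindered neopentyl aldehyde and the C8 ketone may be incomplete (hydrazone formation or hydride transfer at the ketone), or reduction at the hindered centre may stall. The fallback removes the oxygen by a radical route and sets out from 20: excess LiBH(s-Bu)3 (THF, −78 °C) should reduce both carbonyls to the diol F5 with the same axial C8 alcohol. I2, PPh3, imidazole (PhMe, 80 °C) should convert only the primary alcohol into the neopentyl iodide F6, and Bu3SnH, AIBN (PhMe, 80 °C) reduces it; the primary radical cannot reach the isopropenyl group, which is now trans. The fallback comes back to the route at 23.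

**Further compounds**
F1 | step 12 | (3S,4R,7E)-9-hydroxy-3,11-dimethyl-4-[(triethylsilyl)oxy]dodeca-1,7,11-trien-2-yl trifluoromethanesulfonate (C9 epimers) | C=C(OS(=O)(=O)C(F)(F)F)[C@@H](C)[C@H](O[Si](CC)(CC)CC)CC/C=C/C(O)CC(C)=C
F2 | step 12 | (3S,4R,7E)-3,11-dimethyl-9-oxo-4-[(triethylsilyl)oxy]dodeca-1,7,11-trien-2-yl trifluoromethanesulfonate | C=C(OS(=O)(=O)C(F)(F)F)[C@@H](C)[C@H](O[Si](CC)(CC)CC)CC/C=C/C(=O)CC(C)=C
F3 | step 12 | (3S,4R,7E,9Z)-3,11-dimethyl-4,9-bis[(triethylsilyl)oxy]dodeca-1,7,9,11-tetraen-2-yl trifluoromethanesulfonate | C=C(OS(=O)(=O)C(F)(F)F)[C@@H](C)[C@H](O[Si](CC)(CC)CC)CC/C=C/C(O[Si](CC)(CC)CC)=C/C(C)=C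
F4 | step 14 | (3R,4R,5S,9S,10R)-8-oxo-3,9-bis[(triethylsilyl)oxy]eremophil-7(11)-en-14-al | CC(C)=C1C[C@]2(C=O)[C@@H](C)[C@H](O[Si](CC)(CC)CC)CC[C@H]2[C@H](O[Si](CC)(CC)CC)C1=O
F5 | step 15 | 3,9-bis[(triethylsilyl)oxy]eremophil-11-ene-8,14-diol (ring stereocentres as in 23) | C=C(C)[C@@H]1C[C@]2(CO)[C@@H](C)[C@H](O[Si](CC)(CC)CC)CC[C@H]2[C@H](O[Si](CC)(CC)CC)[C@@H]1O
F6 | step 15 | 14-iodo-3,9-bis[(triethylsilyl)oxy]eremophil-11-en-8-ol (ring stereocentres as in 23) | C=C(C)[C@@H]1C[C@]2(CI)[C@@H](C)[C@H](O[Si](CC)(CC)CC)CC[C@H]2[C@H](O[Si](CC)(CC)CC)[C@@H]1O
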